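## Retrosynthetic overview

1. Target 34 comes from macrolactam 31 by C7 carbamoylation and desilylation. The 19-membered lactam 31 is closed by an intramolecular CuI/diamine N-arylation of the C1 primary amide with the aryl bromide of seco-amide 30. This is the only ring formed; the benzene ring is bought.
2. Seco chain 30 is cut at C7–C8: the alkenylzinc from methylalkyne 26 (C8–C15 plus arene) adds under chelation control to α-methoxy aldehyde 7 (C1–C7).
3. Alkyne 26 is cut at C10–C11: BF3-mediated addition of chiral allenylstannane 11 to α-methoxy aldehyde 24 (C11–C15 plus arene).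
4. Aldehyde 24 comes from trans-alkylation of trityl lactone 15 with benzyl bromide 14, the lactone carbonyl becoming the C14 methyl group.
5. Aldehyde 7 comes from the same (S)-lactone 1 by lactol Wittig olefination, so C6 and C12 both derive from 1.

Assumption: chain atoms are numbered C1 (amide carbonyl) to C15 (benzylic CH2), arene C16–C21 with O on C17 and N on C20; the SMILES is read as 2E, 6S, 7S, 8E, 10S, 11R, 12S, 14R.

## Fragment 1: C1–C7 aldehyde

Step 1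
Reactants: 1 (S)-5-(hydroxymethyl)dihydrofuran-2(3H)-one
Product: 2 (S)-5-[(tert-butyldiphenylsilyloxy)methyl]dihydrofuran-2(3H)-one
Conditions: tBuPh2SiCl, imidazole, DMF, 0 °C → rt
Reagents that add atoms: tert-butyl(chloro)diphenylsilane, CC(C)(C)[Si](Cl)(c1ccccc1)c1ccccc1
Why: Imidazole-promoted silyl ether formation at the primary alcohol leaves the lactone stereocentre (future C6) untouched.

Step 2
Reactants: 2 (S)-5-[(tert-butyldiphenylsilyloxy)methyl]dihydrofuran-2(3H)-one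
Product: 3 (5S)-5-[(tert-butyldiphenylsilyloxy)methyl]tetrahydrofuran-2-ol (anomer mixture)
Conditions: iBu2AlH, CH2Cl2, −78 °C
Reagents that add atoms: none
Why: Partial lactone reduction stops at the lactol because the tetrahedral aluminate is stable at −78 °C.

Step 3
Reactants: 3 (5S)-5-[(tert-butyldiphenylsilyloxy)methyl]tetrahydrofuran-2-ol
Product: 4 ethyl (2E,6S)-7-[(tert-butyldiphenylsilyl)oxy]-6-hydroxy-2-methylhept-2-enoate
Conditions: Ph3P=C(CH3)CO2Et, toluene, 80 °C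
Reagents that add atoms: ethyl 2-(triphenylphosphoranylidene)propanoate, CCOC(=O)C(C)=P(c1ccccc1)(c1ccccc1)c1ccccc1
Why: Wittig olefination of the open hydroxy-aldehyde tautomer with a stabilised ylide gives the E-trisubstituted enoate (C2=C3).

Step 4
Reactants: 4 ethyl (2E,6S)-7-[(tert-butyldiphenylsilyl)oxy]-6-hydroxy-2-methylhept-2-enoate
Product: 5 ethyl (2E,6S)-7-[(tert-butyldiphenylsilyl)oxy]-6-methoxy-2-methylhept-2-enoate
Conditions: MeOTf, 2,6-di-tert-butyl-4-methylpyridine, CH2Cl2, 0 °C → rt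
Reagents that add atoms: methyl trifluoromethanesulfonate, COS(=O)(=O)C(F)(F)F
Why: O-Methylation without an alkoxide avoids oxa-Michael closure onto the enoate and silyl migration, with retention at C6.

Step 5
Reactants: 5 ethyl (2E,6S)-7-[(tert-butyldiphenylsilyl)oxy]-6-methoxy-2-methylhept-2-enoate
Product: 6 ethyl (2E,6S)-7-hydroxy-6-methoxy-2-methylhept-2-enoate
Conditions: Bu4NF, AcOH, THF, 0 °C → rt
Reagents that add atoms: none
Why: Buffered fluoride desilylation frees the primary alcohol without touching the enoate.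

Step 6
Reactants: 6 ethyl (2E,6S)-7-hydroxy-6-methoxy-2-methylhept-2-enoate
Product: 7 ethyl (2E,6S)-6-methoxy-2-methyl-7-oxohept-2-enoate
Conditions: Dess–Martin periodinane, CH2Cl2, 0 °C → rt, used crude
Reagents that add atoms: none
Why: Dess–Martin oxidation under near-neutral conditions gives the α-methoxy aldehyde without epimerising C6.

## Fragment 2: allenylstannane

Step 7
Reactants: 8 pent-3-yn-2-one
Product: 9 (S)-pent-3-yn-2-ol
Conditions: RuCl[(S,S)-TsNCHPhCHPhNH2](p-cymene) (0.5 mol %), iPrOH, rt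
Reagents that add atoms: none
Why: Noyori asymmetric transfer hydrogenation of an alkynyl ketone, where the (S,S)-catalyst gives the (S)-propargylic alcohol (the alkynyl group takes the place of the aryl group of acetophenone).

Step 8
Reactants: 9 (S)-pent-3-yn-2-ol
Product: 10 (S)-pent-3-yn-2-yl methanesulfonate
Conditions: MsCl, Et3N, CH2Cl2, −78 °C
Reagents that add atoms: methanesulfonyl chloride, CS(=O)(=O)Cl
Why: O-Sulfonylation activates the propargylic position with no change at carbon.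

Step 9
Reactants: 10 (S)-pent-3-yn-2-yl methanesulfonate
Product: 11 (Ra)-tributyl(penta-2,3-dien-2-yl)stannane
Conditions: Bu3SnH, LiN(iPr)2, THF, 0 °C; CuBr·SMe2, −78 °C; then 10, −78 °C
Reagents that add atoms: tributylstannane, CCCC[SnH](CCCC)CCCC
Why: Anti-SN2' displacement of the propargylic mesylate by the stannylcuprate converts the (S) centre into (Ra) axial chirality.

## Fragment 3: benzyl bromide

Step 10
Reactants: 12 4-bromo-2-methylphenol
Product: 13 (4-bromo-2-methylphenoxy)triisopropylsilane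
Conditions: iPr3SiCl, imidazole, DMF, rt
Reagents that add atoms: chlorotriisopropylsilane, CC(C)[Si](Cl)(C(C)C)C(C)C
Why: Phenol silylation gives an aryl silyl ether robust enough for the steps ahead and removable by fluoride at the end.

Step 11
Reactants: 13 (4-bromo-2-methylphenoxy)triisopropylsilane
Product: 14 [4-bromo-2-(bromomethyl)phenoxy]triisopropylsilane
Conditions: N-bromosuccinimide, 2,2'-azobis(2-methylpropionitrile) (5 mol %), PhCF3, 85 °C
Reagents that add atoms: N-bromosuccinimide, O=C1CCC(=O)N1Br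
Why: Wohl–Ziegler radical bromination is selective for the benzylic methyl group.

## Main line

Step 12
Reactants: 1 (S)-5-(hydroxymethyl)dihydrofuran-2(3H)-one
Product: 15 (S)-5-[(triphenylmethoxy)methyl]dihydrofuran-2(3H)-one
Conditions: Ph3CCl, pyridine, 4-(dimethylamino)pyridine (5 mol %), CH2Cl2, rt
Reagents that add atoms: chlorotriphenylmethane, ClC(c1ccccc1)(c1ccccc1)c1ccccc1
Why: Tritylation of the primary alcohol installs a bulky group that later shields one face of the lactone enolate.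

Step 13
Reactants: 15 (S)-5-[(triphenylmethoxy)methyl]dihydrofuran-2(3H)-one; 14 [4-bromo-2-(bromomethyl)phenoxy]triisopropylsilane
Product: 17 (3R,5S)-3-[[5-bromo-2-(triisopropylsilyloxy)phenyl]methyl]-5-[(triphenylmethoxy)methyl]dihydrofuran-2(3H)-one, via lithium enolate 16 (not isolated)
Conditions: LiN(iPr)2, THF, −78 °C; then 14, −78 → −40 °C
Reagents that add atoms: none
Why: Lactone enolate alkylation (SN2 at the benzylic bromide) occurs anti to the trityloxymethyl group, giving the 3,5-trans lactone that fixes C14 relative to C12.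

Step 14
Reactants: 17 (3R,5S)-3-[[5-bromo-2-(triisopropylsilyloxy)phenyl]methyl]-5-[(triphenylmethoxy)methyl]dihydrofuran-2(3H)-one
Product: 18 (3R,5S)-3-[[5-bromo-2-(triisopropylsilyloxy)phenyl]methyl]-5-[(triphenylmethoxy)methyl]tetrahydrofuran-2-ol (anomer mixture)
Conditions: iBu2AlH, CH2Cl2, −78 °C
Reagents that add atoms: none
Why: Partial reduction of the lactone to the lactol, with ethers and the aryl bromide inert.

Step 15
Reactants: 18 (3R,5S)-3-[[5-bromo-2-(triisopropylsilyloxy)phenyl]methyl]-5-[(triphenylmethoxy)methyl]tetrahydrofuran-2-ol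
Product: 19 N'-[(2R,4S)-2-[[5-bromo-2-(triisopropylsilyloxy)phenyl]methyl]-4-hydroxy-5-(triphenylmethoxy)pentylidene]-4-methylbenzenesulfonohydrazide
Conditions: TsNHNH2, THF/MeOH, rt
Reagents that add atoms: 4-methylbenzenesulfonohydrazide, Cc1ccc(cc1)S(=O)(=O)NN
Why: Hydrazone condensation traps the open hydroxy-aldehyde form of the lactol.

Step 16
Reactants: 19 N'-[(2R,4S)-2-[[5-bromo-2-(triisopropylsilyloxy)phenyl]methyl]-4-hydroxy-5-(triphenylmethoxy)pentylidene]-4-methylbenzenesulfonohydrazide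
Product: 21 (2S,4R)-5-[5-bromo-2-(triisopropylsilyloxy)phenyl]-4-methyl-1-(triphenylmethoxy)pentan-2-ol, via tosylhydrazine 20 (not isolated)
Conditions: catecholborane, CHCl3, 0 °C; then NaOAc·3H2O, 60 °C
Reagents that add atoms: none
Why: Kabalka-type reductive deoxygenation (hydride addition to C=N, sulfinate elimination, loss of N2) turns the former lactone carbonyl into the C14 methyl group without touching C14 itself.

Step 17
Reactants: 21 (2S,4R)-5-[5-bromo-2-(triisopropylsilyloxy)phenyl]-4-methyl-1-(triphenylmethoxy)pentan-2-ol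
Product: 22 [4-bromo-2-[(2R,4S)-4-methoxy-2-methyl-5-(triphenylmethoxy)pentyl]phenoxy]triisopropylsilane
Conditions: MeOTf, 2,6-di-tert-butyl-4-methylpyridine, CH2Cl2, rt
Reagents that add atoms: methyl trifluoromethanesulfonate, COS(=O)(=O)C(F)(F)F
Why: Non-basic O-methylation installs the C12 methoxy group with retention and avoids alkoxide attack on the aryl silyl ether.

Step 18
Reactants: 22 [4-bromo-2-[(2R,4S)-4-methoxy-2-methyl-5-(triphenylmethoxy)pentyl]phenoxy]triisopropylsilane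
Product: 23 (2S,4R)-5-[5-bromo-2-(triisopropylsilyloxy)phenyl]-2-methoxy-4-methylpentan-1-ol
Conditions: p-toluenesulfonic acid monohydrate (10 mol %), MeOH/CH2Cl2, rt
Reagents that add atoms: none
Why: Acid-catalysed SN1 solvolysis removes the trityl ether while the aryl silyl ether and methyl ether survive.

Step 19
Reactants: 23 (2S,4R)-5-[5-bromo-2-(triisopropylsilyloxy)phenyl]-2-methoxy-4-methylpentan-1-ol
Product: 24 (2S,4R)-5-[5-bromo-2-(triisopropylsilyloxy)phenyl]-2-methoxy-4-methylpentanal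
Conditions: Dess–Martin periodinane, CH2Cl2, 0 °C → rt, used crude
Reagents that add atoms: none
Why: Dess–Martin oxidation gives the α-methoxy aldehyde without epimerising C12.

Step 20
Reactants: 24 (2S,4R)-5-[5-bromo-2-(triisopropylsilyloxy)phenyl]-2-methoxy-4-methylpentanal; 11 (Ra)-tributyl(penta-2,3-dien-2-yl)stannane
Product: 25 (4S,5R,6S,8R)-9-[5-bromo-2-(triisopropylsilyloxy)phenyl]-6-methoxy-4,8-dimethylnon-2-yn-5-ol
Conditions: BF3·OEt2, CH2Cl2, −78 °C
Reagents that add atoms: none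
Why: Marshall propargylation through an open transition state: anti-SE2' attack sets C10 (S) and the 10,11-syn relation, and Felkin–Anh addition to the non-chelated α-methoxy aldehyde sets C11 (R, 11,12-anti), a matched pair.

Step 21
Reactants: 25 (4S,5R,6S,8R)-9-[5-bromo-2-(triisopropylsilyloxy)phenyl]-6-methoxy-4,8-dimethylnon-2-yn-5-ol
Product: 26 [4-bromo-2-[(2R,4S,5R,6S)-5-[(tert-butyldimethylsilyl)oxy]-4-methoxy-2,6-dimethylnon-7-yn-1-yl]phenoxy]triisopropylsilane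
Conditions: tBuMe2SiOTf, 2,6-lutidine, CH2Cl2, −78 → 0 °C
Reagents that add atoms: tert-butyldimethylsilyl trifluoromethanesulfonate, CC(C)(C)[Si](C)(C)OS(=O)(=O)C(F)(F)F
Why: The silyl triflate protects the hindered C11 alcohol so that C7–OH is the only free alcohol later.

Step 22
Reactants: 26 [4-bromo-2-[(2R,4S,5R,6S)-5-[(tert-butyldimethylsilyl)oxy]-4-methoxy-2,6-dimethylnon-7-yn-1-yl]phenoxy]triisopropylsilane; 7 ethyl (2E,6S)-6-methoxy-2-methyl-7-oxohept-2-enoate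
Product: 29 ethyl (2E,6S,7S,8E,10S,11R,12S,14R)-15-[5-bromo-2-(triisopropylsilyloxy)phenyl]-11-[(tert-butyldimethylsilyl)oxy]-7-hydroxy-6,12-dimethoxy-2,8,10,14-tetramethylpentadeca-2,8-dienoate, via alkenylzirconocene 27 (not isolated), via alkenylzinc 28 (not isolated)
Conditions: Cp2Zr(H)Cl (1.5 equiv), THF, 45 °C; ZnMe2, toluene, −78 °C; then 7 (2 equiv), −78 → 0 °C
Reagents that add atoms: none
Why: syn-Hydrozirconation puts Zr on the less hindered C8 (giving 8E), Zr-to-Zn transmetalation follows, and Cram-chelate addition to the α-methoxy aldehyde sets C7 (S, 6,7-syn).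

Step 23
Reactants: 29 ethyl (2E,6S,7S,8E,10S,11R,12S,14R)-15-[5-bromo-2-(triisopropylsilyloxy)phenyl]-11-[(tert-butyldimethylsilyl)oxy]-7-hydroxy-6,12-dimethoxy-2,8,10,14-tetramethylpentadeca-2,8-dienoate
Product: 30 (2E,6S,7S,8E,10S,11R,12S,14R)-15-[5-bromo-2-(triisopropylsilyloxy)phenyl]-11-[(tert-butyldimethylsilyl)oxy]-7-hydroxy-6,12-dimethoxy-2,8,10,14-tetramethylpentadeca-2,8-dienamide
Conditions: AlMe3, NH4Cl, toluene, 0 → 50 °C
Reagents that add atoms: ammonium chloride, [NH4+].[Cl-]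
Why: Weinreb aminolysis with the aluminium amide converts the ester directly into the primary amide, the silyl ethers and aryl bromide being inert.

Step 24
Reactants: 30 (2E,6S,7S,8E,10S,11R,12S,14R)-15-[5-bromo-2-(triisopropylsilyloxy)phenyl]-11-[(tert-butyldimethylsilyl)oxy]-7-hydroxy-6,12-dimethoxy-2,8,10,14-tetramethylpentadeca-2,8-dienamide
Product: 31 19-membered lactam (N–C20 bond) carrying 7-OH, 11-O-tert-butyldimethylsilyl and 17-O-triisopropylsilyl groups: (2E,6S,7S,8E,10S,11R,12S,14R)-configured 7-descarbamoyl bis-silyl ether of the target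
Conditions: CuI (20 mol %), MeNHCH2CH2NHMe (40 mol %), K2CO3, toluene (5 mM), 110 °C
Reagents that add atoms: none
Why: Intramolecular Goldberg-type copper-catalysed N-arylation of the primary amide by the unhindered aryl bromide at high dilution closes the meta-bridged macrolactam, the amide N–H reacting in preference to the secondary alcohol.

Step 25
Reactants: 31 macrolactam with free 7-OH
Product: 33 7-O-carbamoyl macrolactam (11-O-tert-butyldimethylsilyl-17-O-triisopropylsilyl ether of the target), via trichloroacetyl carbamate 32 (not isolated)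
Conditions: Cl3CC(O)NCO, CH2Cl2, 0 °C; then neutral Al2O3, rt
Reagents that add atoms: trichloroacetyl isocyanate, O=C=NC(=O)C(Cl)(Cl)Cl
Why: The only free alcohol adds to the acyl isocyanate and the trichloroacetyl group is hydrolysed on alumina, the anilide N–H being unreactive.

Step 26
Reactants: 33 7-O-carbamoyl macrolactam bis-silyl ether
Product: 34 target macrolactam CNP0544610.1
Conditions: HF·pyridine, pyridine, THF, 0 °C → rt
Reagents that add atoms: none
Why: Fluoride-driven cleavage of the alkyl and the aryl silyl ether frees C11–OH and the phenol without affecting carbamate, lactam or alkenes.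

## Compound list

1 | (S)-5-(hydroxymethyl)dihydrofuran-2(3H)-one | O=C1CC[C@@H](CO)O1 | starting material
2 | (S)-5-[(tert-butyldiphenylsilyloxy)methyl]dihydrofuran-2(3H)-one | O=C1CC[C@@H](CO[Si](c2ccccc2)(c2ccccc2)C(C)(C)C)O1 | intermediate
3 | (5S)-5-[(tert-butyldiphenylsilyloxy)methyl]tetrahydrofuran-2-ol (anomer mixture) | OC1CC[C@@H](CO[Si](c2ccccc2)(c2ccccc2)C(C)(C)C)O1 | intermediate
4 | ethyl (2E,6S)-7-[(tert-butyldiphenylsilyl)oxy]-6-hydroxy-2-methylhept-2-enoate | CCOC(=O)/C(C)=C/CC[C@H](O)CO[Si](c1ccccc1)(c1ccccc1)C(C)(C)C | intermediate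
5 | ethyl (2E,6S)-7-[(tert-butyldiphenylsilyl)oxy]-6-methoxy-2-methylhept-2-enoate | CCOC(=O)/C(C)=C/CC[C@H](OC)CO[Si](c1ccccc1)(c1ccccc1)C(C)(C)C | intermediate
6 | ethyl (2E,6S)-7-hydroxy-6-methoxy-2-methylhept-2-enoate | CCOC(=O)/C(C)=C/CC[C@H](OC)CO | intermediate
7 | ethyl (2E,6S)-6-methoxy-2-methyl-7-oxohept-2-enoate | CCOC(=O)/C(C)=C/CC[C@H](OC)C=O | intermediate
8 | pent-3-yn-2-one | CC#CC(C)=O | starting material
9 | (S)-pent-3-yn-2-ol | CC#C[C@H](C)O | intermediate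
10 | (S)-pent-3-yn-2-yl methanesulfonate | CC#C[C@H](C)OS(C)(=O)=O | intermediate
11 | (Ra)-tributyl(penta-2,3-dien-2-yl)stannane | CC([Sn](CCCC)(CCCC)CCCC)=[C@@]=C([H])C | intermediate
12 | 4-bromo-2-methylphenol | Cc1cc(Br)ccc1O | starting material
13 | (4-bromo-2-methylphenoxy)triisopropylsilane | Cc1cc(Br)ccc1O[Si](C(C)C)(C(C)C)C(C)C | intermediate
14 | [4-bromo-2-(bromomethyl)phenoxy]triisopropylsilane | BrCc1cc(Br)ccc1O[Si](C(C)C)(C(C)C)C(C)C | intermediate
15 | (S)-5-[(triphenylmethoxy)methyl]dihydrofuran-2(3H)-one | O=C1CC[C@@H](COC(c2ccccc2)(c2ccccc2)c2ccccc2)O1 | intermediate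
16 | lithium enolate of 15 | [Li]OC1=CC[C@@H](COC(c2ccccc2)(c2ccccc2)c2ccccc2)O1 | intermediate
17 | (3R,5S)-3-[[5-bromo-2-(triisopropylsilyloxy)phenyl]methyl]-5-[(triphenylmethoxy)methyl]dihydrofuran-2(3H)-one | O=C1[C@H](Cc2cc(Br)ccc2O[Si](C(C)C)(C(C)C)C(C)C)C[C@@H](COC(c2ccccc2)(c2ccccc2)c2ccccc2)O1 | intermediate
18 | (3R,5S)-3-[[5-bromo-2-(triisopropylsilyloxy)phenyl]methyl]-5-[(triphenylmethoxy)methyl]tetrahydrofuran-2-ol (anomer mixture) | OC1[C@H](Cc2cc(Br)ccc2O[Si](C(C)C)(C(C)C)C(C)C)C[C@@H](COC(c2ccccc2)(c2ccccc2)c2ccccc2)O1 | intermediate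
19 | N'-[(2R,4S)-2-[[5-bromo-2-(triisopropylsilyloxy)phenyl]methyl]-4-hydroxy-5-(triphenylmethoxy)pentylidene]-4-methylbenzenesulfonohydrazide | Cc1ccc(cc1)S(=O)(=O)NN=C[C@H](Cc1cc(Br)ccc1O[Si](C(C)C)(C(C)C)C(C)C)C[C@H](O)COC(c1ccccc1)(c1ccccc1)c1ccccc1 | intermediate
20 | N'-[(2R,4S)-2-[[5-bromo-2-(triisopropylsilyloxy)phenyl]methyl]-4-hydroxy-5-(triphenylmethoxy)pentyl]-4-methylbenzenesulfonohydrazide (formed as its boron adduct) | Cc1ccc(cc1)S(=O)(=O)NNC[C@H](Cc1cc(Br)ccc1O[Si](C(C)C)(C(C)C)C(C)C)C[C@H](O)COC(c1ccccc1)(c1ccccc1)c1ccccc1 | intermediate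
21 | (2S,4R)-5-[5-bromo-2-(triisopropylsilyloxy)phenyl]-4-methyl-1-(triphenylmethoxy)pentan-2-ol | C[C@H](Cc1cc(Br)ccc1O[Si](C(C)C)(C(C)C)C(C)C)C[C@H](O)COC(c1ccccc1)(c1ccccc1)c1ccccc1 | intermediate
22 | [4-bromo-2-[(2R,4S)-4-methoxy-2-methyl-5-(triphenylmethoxy)pentyl]phenoxy]triisopropylsilane | C[C@H](Cc1cc(Br)ccc1O[Si](C(C)C)(C(C)C)C(C)C)C[C@H](OC)COC(c1ccccc1)(c1ccccc1)c1ccccc1 | intermediate
23 | (2S,4R)-5-[5-bromo-2-(triisopropylsilyloxy)phenyl]-2-methoxy-4-methylpentan-1-ol | C[C@H](Cc1cc(Br)ccc1O[Si](C(C)C)(C(C)C)C(C)C)C[C@H](OC)CO | intermediate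
24 | (2S,4R)-5-[5-bromo-2-(triisopropylsilyloxy)phenyl]-2-methoxy-4-methylpentanal | C[C@H](Cc1cc(Br)ccc1O[Si](C(C)C)(C(C)C)C(C)C)C[C@H](OC)C=O | intermediate
25 | (4S,5R,6S,8R)-9-[5-bromo-2-(triisopropylsilyloxy)phenyl]-6-methoxy-4,8-dimethylnon-2-yn-5-ol | CC#C[C@H](C)[C@@H](O)[C@@H](OC)C[C@H](C)Cc1cc(Br)ccc1O[Si](C(C)C)(C(C)C)C(C)C | intermediate
26 | [4-bromo-2-[(2R,4S,5R,6S)-5-[(tert-butyldimethylsilyl)oxy]-4-methoxy-2,6-dimethylnon-7-yn-1-yl]phenoxy]triisopropylsilane | CC#C[C@H](C)[C@@H](O[Si](C)(C)C(C)(C)C)[C@@H](OC)C[C@H](C)Cc1cc(Br)ccc1O[Si](C(C)C)(C(C)C)C(C)C | intermediate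
27 | (E)-alkenyl(chloro)zirconocene from 26, Zr on C8 (Cp drawn η1) | Cl[Zr](C1C=CC=C1)(C1C=CC=C1)/C(C)=C/[C@H](C)[C@@H](O[Si](C)(C)C(C)(C)C)[C@@H](OC)C[C@H](C)Cc1cc(Br)ccc1O[Si](C(C)C)(C(C)C)C(C)C | intermediate
28 | (E)-alkenyl(methyl)zinc from 27, Zn on C8 | C[Zn]/C(C)=C/[C@H](C)[C@@H](O[Si](C)(C)C(C)(C)C)[C@@H](OC)C[C@H](C)Cc1cc(Br)ccc1O[Si](C(C)C)(C(C)C)C(C)C | intermediate
29 | ethyl (2E,6S,7S,8E,10S,11R,12S,14R)-15-[5-bromo-2-(triisopropylsilyloxy)phenyl]-11-[(tert-butyldimethylsilyl)oxy]-7-hydroxy-6,12-dimethoxy-2,8,10,14-tetramethylpentadeca-2,8-dienoate | CCOC(=O)/C(C)=C/CC[C@H](OC)[C@@H](O)/C(C)=C/[C@H](C)[C@@H](O[Si](C)(C)C(C)(C)C)[C@@H](OC)C[C@H](C)Cc1cc(Br)ccc1O[Si](C(C)C)(C(C)C)C(C)C | intermediate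
30 | (2E,6S,7S,8E,10S,11R,12S,14R)-15-[5-bromo-2-(triisopropylsilyloxy)phenyl]-11-[(tert-butyldimethylsilyl)oxy]-7-hydroxy-6,12-dimethoxy-2,8,10,14-tetramethylpentadeca-2,8-dienamide | NC(=O)/C(C)=C/CC[C@H](OC)[C@@H](O)/C(C)=C/[C@H](C)[C@@H](O[Si](C)(C)C(C)(C)C)[C@@H](OC)C[C@H](C)Cc1cc(Br)ccc1O[Si](C(C)C)(C(C)C)C(C)C | intermediate
31 | 19-membered lactam with 7-OH, 11-O-tert-butyldimethylsilyl, 17-O-triisopropylsilyl | CO[C@H]1C[C@H](C)Cc2cc(ccc2O[Si](C(C)C)(C(C)C)C(C)C)NC(=O)/C(C)=C/CC[C@H](OC)[C@@H](O)/C(C)=C/[C@H](C)[C@H]1O[Si](C)(C)C(C)(C)C | intermediate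
32 | 7-O-(trichloroacetylcarbamoyl) derivative of 31 | CO[C@H]1C[C@H](C)Cc2cc(ccc2O[Si](C(C)C)(C(C)C)C(C)C)NC(=O)/C(C)=C/CC[C@H](OC)[C@@H](OC(=O)NC(=O)C(Cl)(Cl)Cl)/C(C)=C/[C@H](C)[C@H]1O[Si](C)(C)C(C)(C)C | intermediate
33 | 7-O-carbamoyl macrolactam, 11-O-tert-butyldimethylsilyl, 17-O-triisopropylsilyl | CO[C@H]1C[C@H](C)Cc2cc(ccc2O[Si](C(C)C)(C(C)C)C(C)C)NC(=O)/C(C)=C/CC[C@H](OC)[C@@H](OC(N)=O)/C(C)=C/[C@H](C)[C@H]1O[Si](C)(C)C(C)(C)C | intermediate
34 | CNP0544610.1 | CO[C@H]1C[C@H](C)Cc2cc(ccc2O)NC(=O)/C(C)=C/CC[C@H](OC)[C@@H](OC(N)=O)/C(C)=C/[C@H](C)[C@H]1O | target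

## Step count and risks

Total step count: 26 (fragment 1: steps 1–6; fragment 2: steps 7–9; fragment 3: steps 10–11; main line: steps 12–26).
Longest linear sequence: 16 steps (steps 10, 11 and 13–26, starting from 12).

The three steps most likely to fail:

Step 20 (allenylstannane propargylation; the stannane's enantiopurity and the syn/anti ratio are the risks). The fallback sets out from 24 and comes back at 26, building C8–C10 by auxiliary control. Evans boron aldol of 24 with (R)-4-benzyl-3-propanoyl-1,3-oxazolidin-2-one (Bu2BOTf, Et3N, CH2Cl2, −78 → 0 °C) gives the syn-aldol imide F1, the Z-enolate being matched with the 11,12-anti preference of the α-methoxy aldehyde. tBuMe2SiOTf/2,6-lutidine gives the silyl ether F2, and LiBH4 (Et2O/MeOH, 0 °C) cleaves the auxiliary to the primary alcohol F3. Dess–Martin oxidation gives the aldehyde F4, and Colvin homologation with Me3SiCHN2/LiN(iPr)2 (THF, −78 °C → rt) gives the terminal alkyne F5. Deprotonation with LiN(iPr)2 and quenching with MeI gives 26.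

Step 22 (hydrozirconation regiochemistry and chelation-controlled addition). The fallback sets out from 26 and comes back at 29, moving control of C7 from the C–C bond formation to a ketone reduction. Cp2Zr(H)Cl then I2 gives the (E)-vinyl iodide F6. CrCl2/NiCl2 (1 mol %) coupling with 7 in DMSO gives the allylic alcohol F7 as a C7 epimer mixture, and Dess–Martin oxidation converges both epimers to the enone F8. Reduction with catecholborane and (S)-1-methyl-3,3-diphenyltetrahydro-1H,3H-pyrrolo[1,2-c][1,3,2]oxazaborole (20 mol %, toluene, −78 °C; the alkenyl group acts as the large substituent, reinforced by the Felkin preference) gives 29.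

Step 24 (copper-catalysed macrocyclic N-arylation of an electron-rich aryl bromide). The fallback sets out from 29 and comes back at 31, closing the ring by amide bond formation instead. Amination of 29 with benzophenone imine (Pd2(dba)3, 2,2'-bis(diphenylphosphino)-1,1'-binaphthyl, Cs2CO3, toluene, 100 °C) gives the N-aryl imine F9. NH2OH·HCl/NaOAc in MeOH releases the aniline F10, and Me3SnOH (1,2-dichloroethane, 80 °C) hydrolyses the ethyl ester to the amino acid F11. Macrolactamisation with bis(2-oxo-3-oxazolidinyl)phosphinic chloride and iPr2NEt (toluene, 2 mM, 85 °C) gives 31; lactonisation through C7–OH is excluded because it would place the E-alkene in a seven-membered ring.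

## Further compounds

F1 | step 20 | (R)-4-benzyl-3-[(2R,3R,4S,6R)-7-[5-bromo-2-(triisopropylsilyloxy)phenyl]-3-hydroxy-4-methoxy-2,6-dimethylheptanoyl]-1,3-oxazolidin-2-one | O=C1OC[C@@H](Cc2ccccc2)N1C(=O)[C@H](C)[C@@H](O)[C@@H](OC)C[C@H](C)Cc1cc(Br)ccc1O[Si](C(C)C)(C(C)C)C(C)C
F2 | step 20 | (R)-4-benzyl-3-[(2R,3R,4S,6R)-7-[5-bromo-2-(triisopropylsilyloxy)phenyl]-3-[(tert-butyldimethylsilyl)oxy]-4-methoxy-2,6-dimethylheptanoyl]-1,3-oxazolidin-2-one | O=C1OC[C@@H](Cc2ccccc2)N1C(=O)[C@H](C)[C@@H](O[Si](C)(C)C(C)(C)C)[C@@H](OC)C[C@H](C)Cc1cc(Br)ccc1O[Si](C(C)C)(C(C)C)C(C)C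
F3 | step 20 | (2S,3R,4S,6R)-7-[5-bromo-2-(triisopropylsilyloxy)phenyl]-3-[(tert-butyldimethylsilyl)oxy]-4-methoxy-2,6-dimethylheptan-1-ol | OC[C@H](C)[C@@H](O[Si](C)(C)C(C)(C)C)[C@@H](OC)C[C@H](C)Cc1cc(Br)ccc1O[Si](C(C)C)(C(C)C)C(C)C
F4 | step 20 | (2R,3R,4S,6R)-7-[5-bromo-2-(triisopropylsilyloxy)phenyl]-3-[(tert-butyldimethylsilyl)oxy]-4-methoxy-2,6-dimethylheptanal | O=C[C@H](C)[C@@H](O[Si](C)(C)C(C)(C)C)[C@@H](OC)C[C@H](C)Cc1cc(Br)ccc1O[Si](C(C)C)(C(C)C)C(C)C
F5 | step 20 | [4-bromo-2-[(2R,4S,5R,6S)-5-[(tert-butyldimethylsilyl)oxy]-4-methoxy-2,6-dimethyloct-7-yn-1-yl]phenoxy]triisopropylsilane | C#C[C@H](C)[C@@H](O[Si](C)(C)C(C)(C)C)[C@@H](OC)C[C@H](C)Cc1cc(Br)ccc1O[Si](C(C)C)(C(C)C)C(C)C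
F6 | step 22 | [4-bromo-2-[(2R,4S,5R,6S,7E)-5-[(tert-butyldimethylsilyl)oxy]-8-iodo-4-methoxy-2,6-dimethylnon-7-en-1-yl]phenoxy]triisopropylsilane | I/C(C)=C/[C@H](C)[C@@H](O[Si](C)(C)C(C)(C)C)[C@@H](OC)C[C@H](C)Cc1cc(Br)ccc1O[Si](C(C)C)(C(C)C)C(C)C
F7 | step 22 | ethyl (2E,6S,8E,10S,11R,12S,14R)-15-[5-bromo-2-(triisopropylsilyloxy)phenyl]-11-[(tert-butyldimethylsilyl)oxy]-7-hydroxy-6,12-dimethoxy-2,8,10,14-tetramethylpentadeca-2,8-dienoate (7R/7S mixture) | CCOC(=O)/C(C)=C/CC[C@H](OC)C(O)/C(C)=C/[C@H](C)[C@@H](O[Si](C)(C)C(C)(C)C)[C@@H](OC)C[C@H](C)Cc1cc(Br)ccc1O[Si](C(C)C)(C(C)C)C(C)C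
F8 | step 22 | ethyl (2E,6S,8E,10S,11R,12S,14R)-15-[5-bromo-2-(triisopropylsilyloxy)phenyl]-11-[(tert-butyldimethylsilyl)oxy]-6,12-dimethoxy-2,8,10,14-tetramethyl-7-oxopentadeca-2,8-dienoate | CCOC(=O)/C(C)=C/CC[C@H](OC)C(=O)/C(C)=C/[C@H](C)[C@@H](O[Si](C)(C)C(C)(C)C)[C@@H](OC)C[C@H](C)Cc1cc(Br)ccc1O[Si](C(C)C)(C(C)C)C(C)C
F9 | step 24 | ethyl (2E,6S,7S,8E,10S,11R,12S,14R)-11-[(tert-butyldimethylsilyl)oxy]-15-[5-[(diphenylmethylidene)amino]-2-(triisopropylsilyloxy)phenyl]-7-hydroxy-6,12-dimethoxy-2,8,10,14-tetramethylpentadeca-2,8-dienoate | CCOC(=O)/C(C)=C/CC[C@H](OC)[C@@H](O)/C(C)=C/[C@H](C)[C@@H](O[Si](C)(C)C(C)(C)C)[C@@H](OC)C[C@H](C)Cc1cc(N=C(c2ccccc2)c2ccccc2)ccc1O[Si](C(C)C)(C(C)C)C(C)C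
F10 | step 24 | ethyl (2E,6S,7S,8E,10S,11R,12S,14R)-15-[5-amino-2-(triisopropylsilyloxy)phenyl]-11-[(tert-butyldimethylsilyl)oxy]-7-hydroxy-6,12-dimethoxy-2,8,10,14-tetramethylpentadeca-2,8-dienoate | CCOC(=O)/C(C)=C/CC[C@H](OC)[C@@H](O)/C(C)=C/[C@H](C)[C@@H](O[Si](C)(C)C(C)(C)C)[C@@H](OC)C[C@H](C)Cc1cc(N)ccc1O[Si](C(C)C)(C(C)C)C(C)C
F11 | step 24 | (2E,6S,7S,8E,10S,11R,12S,14R)-15-[5-amino-2-(triisopropylsilyloxy)phenyl]-11-[(tert-butyldimethylsilyl)oxy]-7-hydroxy-6,12-dimethoxy-2,8,10,14-tetramethylpentadeca-2,8-dienoic acid | OC(=O)/C(C)=C/CC[C@H](OC)[C@@H](O)/C(C)=C/[C@H](C)[C@@H](O[Si](C)(C)C(C)(C)C)[C@@H](OC)C[C@H](C)Cc1cc(N)ccc1O[Si](C(C)C)(C(C)C)C(C)C
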